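**Plan**
Cuts: the three O–Si bonds come off last. Ring C is cut at C4–C4a (acylation) and O1–C2 (etherification), and C2–C3 goes back to formaldehyde plus an arylacetyl imide. Ring D is cut at O–C(CH3)2, and ring B at C3'–C4', C1'–C2' and C4'–C5'.
Enabling feature: ring B is a resorcinol with oxygen at C2' and C4', carbon substituents at C1' and C3' on both sides of C2', and hydrogen at C5' and C6'. A 2-substituted vinylketene and a 1-siloxyalkyne give exactly this pattern, with the C4' hydroxyl free and the C2' oxygen silylated.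
Forward order: ring B (benzannulation), ring D (oxidative closure on the only free phenol), the side-chain stereocentre, the ether link to ring A, ring C, then global desilylation.
Stereochemistry: the single centre C3 (R) is set by an Evans boron aldol of the (R)-4-benzyloxazolidinone imide with formaldehyde. It is then carried only through weakly basic or base-free steps.

Key step: step 5

Remark: isoflavanone numbering is used (O1 to C8a for rings C and A, primed atoms for ring B, ring D is the dimethylpyran). The centre written in the SMILES is C3 and reads R (C4 > C2 > C1' > H).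

Step 1
Reactants: 1 methyl 4-chloro-4-oxobutanoate; 2 ethyl vinyl ether
Product: 4 methyl 2-(2-ethoxy-4-oxocyclobutyl)acetate (racemic cis/trans mixture), via (methoxycarbonylmethyl)ketene 3 (not isolated)
Conditions: Et3N, 2 (5 equiv), MeCN, sealed vessel, 80 °C, slow addition of 1
Reagents that add atoms: none
Why: Dehydrochlorination of 1 gives aldoketene 3, which undergoes the thermal ketene–enol ether [2+2] cycloaddition with its carbonyl carbon bonding to the nucleophilic CH2 end of 2, so the ethoxy group sits on the ring carbon next to the one carrying the acetate arm, while excess 2 and slow addition hold back ketene dimerisation.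

Step 2
Reactants: 4 methyl 2-(2-ethoxy-4-oxocyclobutyl)acetate
Product: 5 methyl 2-(4-oxocyclobut-1-en-1-yl)acetate
Conditions: activated basic Al2O3, Et2O, rt, short contact; used at once
Reagents that add atoms: none
Why: E1cB loss of alcohol from a 3-alkoxycyclobutanone is a classical entry to cyclobutenones, and because enolisation is reversible and loss of ethoxide is rate-limiting the more substituted enolate and the trisubstituted C2=C3 alkene should be favoured, while the alumina binds the ethanol so that it cannot add back and its mild basicity spares the acidic CH2 of the arm.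

Step 3
Reactants: 6 prenyl bromide; 7 ethynylmagnesium bromide
Product: 8 5-methylhex-4-en-1-yne
Conditions: CuCl (5 mol %), THF, 0 to 40 °C, excess 7
Reagents that add atoms: none
Why: Copper-catalysed coupling of an alkynyl Grignard reagent with an allylic bromide takes place at the unhindered primary carbon of 6 (SN2 rather than SN2') and should give the skipped enyne.

Step 4
Reactants: 8 5-methylhex-4-en-1-yne
Product: 11 5-methyl-1-(triisopropylsilyloxy)hex-4-en-1-yne, via lithium acetylide 9 (not isolated), via lithium ynolate 10 (not isolated)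
Conditions: n-BuLi (1.0 equiv), THF, −78 °C; t-BuOOLi (from t-BuOOH and LiN(SiMe3)2), −78 to 0 °C; TIPSOTf, −78 to 0 °C
Reagents that add atoms: tert-butyl hydroperoxide, CC(C)(C)OO; triisopropylsilyl trifluoromethanesulfonate, CC(C)[Si](C(C)C)(C(C)C)OS(=O)(=O)C(F)(F)F
Why: In the known acetylide-to-ynolate oxidation the acetylide attacks the peroxide oxygen and expels tert-butoxide, the hard and bulky silyl triflate then traps ynolate 10 on oxygen, and the nucleophilic peroxide leaves the trisubstituted alkene untouched.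

Step 5
Reactants: 5 methyl 2-(4-oxocyclobut-1-en-1-yl)acetate; 11 5-methyl-1-(triisopropylsilyloxy)hex-4-en-1-yne
Product: 16 methyl 2-[4-hydroxy-3-(3-methylbut-2-en-1-yl)-2-(triisopropylsilyloxy)phenyl]acetate, via vinylketene 12 (not isolated), via 4-vinylcyclobutenone 13 (not isolated), via dienylketene 14 (not isolated), via cyclohexa-2,4-dienone 15 (not isolated)
Conditions: 11 (1.3 equiv), toluene, 80 °C, slow addition of 5, then 110 °C
Reagents that add atoms: none
Why: On heating, 5 opens by a 4π electrocyclic reaction to vinylketene 12, whose ketene unit adds 11 in a [2+2] cycloaddition to give 13 (new bonds C3'–C4' and C1'–C2'), 13 opens again (4π) to dienylketene 14, and 14 closes to dienone 15 (new bond C4'–C5'), which tautomerises to phenol 16. This is the Danheiser benzannulation in its siloxyalkyne version, known to turn cyclobutenones into resorcinol monosilyl ethers. Ring B is closed in a disrotatory 6π electrocyclisation between the ketene carbon (C4') and the terminal vinyl carbon (C5', the former ring CH2 of 5). No stereocentre remains, since the quaternary carbon of 13 is transient and is flattened in the second ring opening. The step needs a single regiochemistry in the [2+2] event, and the polarisation of the ynol ether secures it: the prenyl-bearing carbon remote from oxygen is the nucleophilic end and bonds to the ketene carbonyl carbon, so the carbonyl oxygen becomes the free C4' hydroxyl, the silyloxy group lands on C2' and the 2-substituent of 5 on C1'. The electron-rich alkyne should outrun the prenyl alkene as ketenophile, and slow addition of 5 to excess 11 keeps the ketene from acylating the phenol as it forms.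

Step 6
Reactants: 16 methyl 2-[4-hydroxy-3-(3-methylbut-2-en-1-yl)-2-(triisopropylsilyloxy)phenyl]acetate
Product: 18 methyl 2-[2,2-dimethyl-5-(triisopropylsilyloxy)-2H-chromen-6-yl]acetate, via ortho-quinone methide 17 (not isolated)
Conditions: DDQ (1.1 equiv), toluene, 80 °C
Reagents that add atoms: none
Why: In the known oxidative cyclisation of ortho-prenylphenols DDQ takes hydride from the benzylic and allylic CH2 to give quinone methide 17, whose oxa-6π electrocyclisation forms the O–C(CH3)2 bond, and since only the C4' oxygen is free only the angular chromene can arise.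

Step 7
Reactants: 18 methyl 2-[2,2-dimethyl-5-(triisopropylsilyloxy)-2H-chromen-6-yl]acetate
Product: 19 2-[2,2-dimethyl-5-(triisopropylsilyloxy)-2H-chromen-6-yl]acetic acid
Conditions: LiOH, THF–MeOH–H2O, 0 °C to rt; then cold 1 M HCl
Reagents that add atoms: lithium hydroxide, [Li+].[OH-]
Why: This is ordinary saponification of an unhindered methyl ester, which the chromene and the aryl silyl ether (shielded by two ortho substituents) should tolerate.

Step 8
Reactants: 19 2-[2,2-dimethyl-5-(triisopropylsilyloxy)-2H-chromen-6-yl]acetic acid; 20 (R)-4-benzyl-2-oxazolidinone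
Product: 22 (R)-4-benzyl-3-{2-[2,2-dimethyl-5-(triisopropylsilyloxy)-2H-chromen-6-yl]acetyl}oxazolidin-2-one, via mixed pivalic anhydride 21 (not isolated)
Conditions: PivCl, Et3N, THF, −20 °C; then 20, LiCl, rt
Reagents that add atoms: none
Why: This is standard N-acylation of an Evans oxazolidinone through the mixed pivalic anhydride with LiCl and amine activation, which needs no strong base.

Step 9
Reactants: 22 (R)-4-benzyl-3-{2-[2,2-dimethyl-5-(triisopropylsilyloxy)-2H-chromen-6-yl]acetyl}oxazolidin-2-one
Product: 25 (R)-4-benzyl-3-{(2R)-2-[2,2-dimethyl-5-(triisopropylsilyloxy)-2H-chromen-6-yl]-3-hydroxypropanoyl}oxazolidin-2-one, via Z-boron enolate 23 (not isolated), via boron aldolate 24 (not isolated)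
Conditions: Bu2BOTf, Et3N, CH2Cl2, −78 to 0 °C; CH2O gas (cracked paraformaldehyde), −78 °C; pH 7 buffer, MeOH, H2O2, 0 °C
Reagents that add atoms: formaldehyde, C=O
Why: In this Evans boron aldol with formaldehyde, soft enolisation gives Z-enolate 23, which reacts through the closed, dipole-opposed transition state on the face away from the benzyl group (the sense in which the (R)-auxiliary gives 2R syn aldols), so the future C3 is set as R, and no free strong Lewis acid is present that could attack the chromene.

Step 10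
Reactants: 26 phloroglucinol
Product: 27 3,5-bis(triisopropylsilyloxy)phenol
Conditions: TIPSCl (2.0 equiv), imidazole, DMF, 0 °C to rt
Reagents that add atoms: triisopropylsilyl chloride, CC(C)[Si](Cl)(C(C)C)C(C)C
Why: This is statistical double silylation of a symmetrical triol, in which the bulk of the silyl group slows the third silylation and the under- and over-silylated material can be separated and recycled.

Step 11
Reactants: 25 (R)-4-benzyl-3-{(2R)-2-[2,2-dimethyl-5-(triisopropylsilyloxy)-2H-chromen-6-yl]-3-hydroxypropanoyl}oxazolidin-2-one; 27 3,5-bis(triisopropylsilyloxy)phenol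
Product: 28 (R)-4-benzyl-3-{(2R)-3-[3,5-bis(triisopropylsilyloxy)phenoxy]-2-[2,2-dimethyl-5-(triisopropylsilyloxy)-2H-chromen-6-yl]propanoyl}oxazolidin-2-one
Conditions: PPh3, DIAD, toluene, 0 °C to rt
Reagents that add atoms: none
Why: Mitsunobu etherification of a primary alcohol with a phenol forms O1–C2 without touching the stereocentre, and allylic 1,3-strain in the α-branched imide keeps the α-C–H bond out of alignment with the carbonyl π system, which disfavours β-elimination.

Step 12
Reactants: 28 (R)-4-benzyl-3-{(2R)-3-[3,5-bis(triisopropylsilyloxy)phenoxy]-2-[2,2-dimethyl-5-(triisopropylsilyloxy)-2H-chromen-6-yl]propanoyl}oxazolidin-2-one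
Product: 30 (2R)-3-[3,5-bis(triisopropylsilyloxy)phenoxy]-2-[2,2-dimethyl-5-(triisopropylsilyloxy)-2H-chromen-6-yl]propanoic acid, via peroxy acid 29 (not isolated)
Conditions: LiOH, H2O2, THF–H2O, 0 °C; Na2SO3; then cold 1 M HCl
Reagents that add atoms: hydrogen peroxide, OO
Why: Hydroperoxide cleavage of an Evans imide is selective for the exocyclic carbonyl and only weakly basic, so neither epimerisation of the α-aryl centre nor loss of aryloxide is expected, the aryl triisopropylsilyl ethers hold, and sulfite reduces 29 to 30.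

Step 13
Reactants: 30 (2R)-3-[3,5-bis(triisopropylsilyloxy)phenoxy]-2-[2,2-dimethyl-5-(triisopropylsilyloxy)-2H-chromen-6-yl]propanoic acid
Product: 32 (3R)-3-[2,2-dimethyl-5-(triisopropylsilyloxy)-2H-chromen-6-yl]-5,7-bis(triisopropylsilyloxy)chroman-4-one, via mixed trifluoroacetic anhydride 31 (not isolated)
Conditions: (CF3CO)2O (1.2 equiv), CH2Cl2, high dilution, −10 to 0 °C
Reagents that add atoms: none
Why: In this intramolecular Friedel–Crafts acylation through mixed anhydride 31 (the known way from 3-aryloxy-2-arylpropanoic acids to non-racemic isoflavanones) the phloroglucinol-type ring needs no metal Lewis acid, its two positions ortho to the OCH2 group are equivalent, the six-membered ring C closes at C4–C4a, and the absence of base rules out a ketene and hence racemisation by that path.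

Step 14
Reactants: 32 (3R)-3-[2,2-dimethyl-5-(triisopropylsilyloxy)-2H-chromen-6-yl]-5,7-bis(triisopropylsilyloxy)chroman-4-one
Product: 33 (3R)-5,7-dihydroxy-3-(5-hydroxy-2,2-dimethyl-2H-chromen-6-yl)chroman-4-one (target)
Conditions: HF·pyridine, pyridine, THF, 0 °C to rt
Reagents that add atoms: none
Why: Fluoride cleavage of aryl silyl ethers in a mildly acidic, buffered medium frees all three phenols at once, avoids free phenoxide that could enolise C3, and leaves the chromene intact.

**Compound list**
1 | methyl 4-chloro-4-oxobutanoate | COC(=O)CCC(=O)Cl | starting material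
2 | ethyl vinyl ether | C=COCC | starting material
3 | (methoxycarbonylmethyl)ketene (methyl 4-oxobut-3-enoate) | COC(=O)CC=C=O | intermediate
4 | methyl 2-(2-ethoxy-4-oxocyclobutyl)acetate, racemic cis/trans mixture | CCOC1CC(=O)C1CC(=O)OC | intermediate
5 | methyl 2-(4-oxocyclobut-1-en-1-yl)acetate | COC(=O)CC1=CCC1=O | intermediate
6 | prenyl bromide (1-bromo-3-methylbut-2-ene) | CC(C)=CCBr | starting material
7 | ethynylmagnesium bromide | C#C[Mg]Br | starting material
8 | 5-methylhex-4-en-1-yne | CC(C)=CCC#C | intermediate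
9 | lithium 5-methylhex-4-en-1-yn-1-ide | CC(C)=CCC#C[Li] | intermediate
10 | lithium 5-methylhex-4-en-1-yn-1-olate | CC(C)=CCC#C[O-].[Li+] | intermediate
11 | 5-methyl-1-(triisopropylsilyloxy)hex-4-en-1-yne | CC(C)=CCC#CO[Si](C(C)C)(C(C)C)C(C)C | intermediate
12 | vinylketene, methyl 3-(oxomethylidene)pent-4-enoate | COC(=O)CC(C=C)=C=O | intermediate
13 | methyl 2-[1-ethenyl-3-(3-methylbut-2-en-1-yl)-4-oxo-2-(triisopropylsilyloxy)cyclobut-2-en-1-yl]acetate, racemic | COC(=O)CC1(C=C)C(=O)C(CC=C(C)C)=C1O[Si](C(C)C)(C(C)C)C(C)C | intermediate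
14 | dienylketene, methyl (3E)-3-ethenyl-8-methyl-5-(oxomethylidene)-4-(triisopropylsilyloxy)nona-3,7-dienoate | C=C/C(CC(=O)OC)=C(/O[Si](C(C)C)(C(C)C)C(C)C)C(CC=C(C)C)=C=O | intermediate
15 | methyl 2-[5-(3-methylbut-2-en-1-yl)-4-oxo-6-(triisopropylsilyloxy)cyclohexa-1,5-dien-1-yl]acetate | COC(=O)CC1=CCC(=O)C(CC=C(C)C)=C1O[Si](C(C)C)(C(C)C)C(C)C | intermediate
16 | methyl 2-[4-hydroxy-3-(3-methylbut-2-en-1-yl)-2-(triisopropylsilyloxy)phenyl]acetate | COC(=O)Cc1ccc(O)c(CC=C(C)C)c1O[Si](C(C)C)(C(C)C)C(C)C | intermediate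
17 | ortho-quinone methide from 16 (C4' carbonyl, exocyclic C3'=CH–CH=C(CH3)2 turned toward the carbonyl) | COC(=O)CC1=C(O[Si](C(C)C)(C(C)C)C(C)C)/C(=C/C=C(C)C)C(=O)C=C1 | intermediate
18 | methyl 2-[2,2-dimethyl-5-(triisopropylsilyloxy)-2H-chromen-6-yl]acetate | COC(=O)Cc1ccc2OC(C)(C)C=Cc2c1O[Si](C(C)C)(C(C)C)C(C)C | intermediate
19 | 2-[2,2-dimethyl-5-(triisopropylsilyloxy)-2H-chromen-6-yl]acetic acid | OC(=O)Cc1ccc2OC(C)(C)C=Cc2c1O[Si](C(C)C)(C(C)C)C(C)C | intermediate
20 | (R)-4-benzyl-2-oxazolidinone | O=C1N[C@H](Cc2ccccc2)CO1 | starting material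
21 | mixed anhydride of 19 and pivalic acid | CC(C)(C)C(=O)OC(=O)Cc1ccc2OC(C)(C)C=Cc2c1O[Si](C(C)C)(C(C)C)C(C)C | intermediate
22 | (R)-4-benzyl-3-{2-[2,2-dimethyl-5-(triisopropylsilyloxy)-2H-chromen-6-yl]acetyl}oxazolidin-2-one | O=C(Cc1ccc2OC(C)(C)C=Cc2c1O[Si](C(C)C)(C(C)C)C(C)C)N1[C@H](Cc2ccccc2)COC1=O | intermediate
23 | Z-dibutylboron enolate of 22 | CCCCB(CCCC)O/C(=C\c1ccc2OC(C)(C)C=Cc2c1O[Si](C(C)C)(C(C)C)C(C)C)N1[C@H](Cc2ccccc2)COC1=O | intermediate
24 | dibutylboron aldolate of 25 | CCCCB(CCCC)OC[C@@H](c1ccc2OC(C)(C)C=Cc2c1O[Si](C(C)C)(C(C)C)C(C)C)C(=O)N1[C@H](Cc2ccccc2)COC1=O | intermediate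
25 | (R)-4-benzyl-3-{(2R)-2-[2,2-dimethyl-5-(triisopropylsilyloxy)-2H-chromen-6-yl]-3-hydroxypropanoyl}oxazolidin-2-one | OC[C@@H](c1ccc2OC(C)(C)C=Cc2c1O[Si](C(C)C)(C(C)C)C(C)C)C(=O)N1[C@H](Cc2ccccc2)COC1=O | intermediate
26 | phloroglucinol | Oc1cc(O)cc(O)c1 | starting material
27 | 3,5-bis(triisopropylsilyloxy)phenol | Oc1cc(O[Si](C(C)C)(C(C)C)C(C)C)cc(O[Si](C(C)C)(C(C)C)C(C)C)c1 | intermediate
28 | (R)-4-benzyl-3-{(2R)-3-[3,5-bis(triisopropylsilyloxy)phenoxy]-2-[2,2-dimethyl-5-(triisopropylsilyloxy)-2H-chromen-6-yl]propanoyl}oxazolidin-2-one | CC(C)[Si](C(C)C)(C(C)C)Oc1cc(OC[C@@H](c2ccc3OC(C)(C)C=Cc3c2O[Si](C(C)C)(C(C)C)C(C)C)C(=O)N2[C@H](Cc3ccccc3)COC2=O)cc(O[Si](C(C)C)(C(C)C)C(C)C)c1 | intermediate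
29 | peroxy acid of 30 | CC(C)[Si](C(C)C)(C(C)C)Oc1cc(OC[C@@H](c2ccc3OC(C)(C)C=Cc3c2O[Si](C(C)C)(C(C)C)C(C)C)C(=O)OO)cc(O[Si](C(C)C)(C(C)C)C(C)C)c1 | intermediate
30 | (2R)-3-[3,5-bis(triisopropylsilyloxy)phenoxy]-2-[2,2-dimethyl-5-(triisopropylsilyloxy)-2H-chromen-6-yl]propanoic acid | CC(C)[Si](C(C)C)(C(C)C)Oc1cc(OC[C@@H](c2ccc3OC(C)(C)C=Cc3c2O[Si](C(C)C)(C(C)C)C(C)C)C(=O)O)cc(O[Si](C(C)C)(C(C)C)C(C)C)c1 | intermediate
31 | mixed anhydride of 30 and trifluoroacetic acid | CC(C)[Si](C(C)C)(C(C)C)Oc1cc(OC[C@@H](c2ccc3OC(C)(C)C=Cc3c2O[Si](C(C)C)(C(C)C)C(C)C)C(=O)OC(=O)C(F)(F)F)cc(O[Si](C(C)C)(C(C)C)C(C)C)c1 | intermediate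
32 | (3R)-3-[2,2-dimethyl-5-(triisopropylsilyloxy)-2H-chromen-6-yl]-5,7-bis(triisopropylsilyloxy)chroman-4-one | CC1(C)C=Cc2c(ccc([C@@H]3COc4cc(O[Si](C(C)C)(C(C)C)C(C)C)cc(O[Si](C(C)C)(C(C)C)C(C)C)c4C3=O)c2O[Si](C(C)C)(C(C)C)C(C)C)O1 | intermediate
33 | (3R)-5,7-dihydroxy-3-(5-hydroxy-2,2-dimethyl-2H-chromen-6-yl)chroman-4-one | CC1(C)C=Cc2c(ccc([C@@H]3COc4cc(O)cc(O)c4C3=O)c2O)O1 | target

**Step count and risks**
Total step count: 14. Longest linear sequence: 11 steps (1, 2, 5, 6, 7, 8, 9, 11, 12, 13, 14).

Steps most likely to fail: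

Step 2. Three processes threaten it. Ethanol may add back to the strained enone. Ethoxide may be lost toward the ring CH2 instead of the substituted carbon. The ring double bond may migrate out of the ring into conjugation with the ester. The fallback reaches the same vinylketene without any cyclobutenone. It sets out from 1. Stille acylation of 1 with tributyl(vinyl)stannane and Pd(PPh3)4 should give methyl 4-oxohex-5-enoate F1. Its ketone enolate (LiN(SiMe3)2, −78 °C) is acylated with 2,2,2-trifluoroethyl trifluoroacetate to give methyl 4-oxo-3-(trifluoroacetyl)hex-5-enoate F2. This is treated without isolation with methanesulfonyl azide, Et3N and water (detrifluoroacetylative diazo transfer) to give methyl 3-diazo-4-oxohex-5-enoate F3. Irradiation of F3 at 254 nm in the presence of 11 triggers a photochemical Wolff rearrangement with vinyl migration to ketene 12. Brief heating at 80 °C then runs the cascade through 13, 14 and 15. The fallback comes back to the route at 16.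

Step 11. The activated primary oxygen may be lost by β-elimination, with dehydration to the acrylimide. Unselective conjugate addition of the phenol would then erase the configuration at the future C3. In the fallback the ether oxygen arrives together with C2, so no activated β-oxygen ever sits next to the acidic C–H. It sets out from 19 and 27.
- A chelated sodium enolate is alkylated on the face opposite to the one used in the boron aldol. Therefore 19 is joined under the conditions of step 8 to commercial (S)-4-benzyl-2-oxazolidinone, giving (S)-4-benzyl-3-{2-[2,2-dimethyl-5-(triisopropylsilyloxy)-2H-chromen-6-yl]acetyl}oxazolidin-2-one F4.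
- Phenol 27 with NaH, NaI and chloromethyl methyl sulfide gives 1-(methylthiomethoxy)-3,5-bis(triisopropylsilyloxy)benzene F5. SO2Cl2 in CH2Cl2 at −78 °C with cyclohexene as scavenger converts this into 1-(chloromethoxy)-3,5-bis(triisopropylsilyloxy)benzene F6.
- Evans alkylation of F4 (NaN(SiMe3)2, THF, −78 °C) with F6 should give (S)-4-benzyl-3-{(2R)-3-[3,5-bis(triisopropylsilyloxy)phenoxy]-2-[2,2-dimethyl-5-(triisopropylsilyloxy)-2H-chromen-6-yl]propanoyl}oxazolidin-2-one F7.
- LiOH and H2O2 as in step 12 bring the sequence back to the route at 30.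

Step 13. Acid-promoted enolisation of the mixed anhydride or of the ketone may erode the configuration at C3. Protonation of the chromene double bond and loss of the silyl group next to the carbonyl are lesser worries. The fallback moves stereocontrol from the auxiliary to a catalyst acting on the finished ring system. It sets out from 32 of whatever enantiomeric purity. Noyori–Ikariya transfer hydrogenation with RuCl(p-cymene)[(R,R)-TsDPEN] in HCO2H–Et3N runs as a dynamic kinetic resolution: C3 epimerises through the enol while the 3R ketone is reduced faster. This should give (3R,4R)-cis-3-[2,2-dimethyl-5-(triisopropylsilyloxy)-2H-chromen-6-yl]-5,7-bis(triisopropylsilyloxy)chroman-4-ol F8. Oxidation with Dess–Martin periodinane in CH2Cl2 at 0 °C, a neutral medium, returns to the route at 32.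

**Further compounds**
F1 | step 2 | methyl 4-oxohex-5-enoate | C=CC(=O)CCC(=O)OC
F2 | step 2 | methyl 4-oxo-3-(trifluoroacetyl)hex-5-enoate | C=CC(=O)C(CC(=O)OC)C(=O)C(F)(F)F
F3 | step 2 | methyl 3-diazo-4-oxohex-5-enoate | C=CC(=O)C(=[N+]=[N-])CC(=O)OC
F4 | step 11 | (S)-4-benzyl-3-{2-[2,2-dimethyl-5-(triisopropylsilyloxy)-2H-chromen-6-yl]acetyl}oxazolidin-2-one | O=C(Cc1ccc2OC(C)(C)C=Cc2c1O[Si](C(C)C)(C(C)C)C(C)C)N1[C@@H](Cc2ccccc2)COC1=O
F5 | step 11 | 1-(methylthiomethoxy)-3,5-bis(triisopropylsilyloxy)benzene | CSCOc1cc(O[Si](C(C)C)(C(C)C)C(C)C)cc(O[Si](C(C)C)(C(C)C)C(C)C)c1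
F6 | step 11 | 1-(chloromethoxy)-3,5-bis(triisopropylsilyloxy)benzene | ClCOc1cc(O[Si](C(C)C)(C(C)C)C(C)C)cc(O[Si](C(C)C)(C(C)C)C(C)C)c1
F7 | step 11 | (S)-4-benzyl-3-{(2R)-3-[3,5-bis(triisopropylsilyloxy)phenoxy]-2-[2,2-dimethyl-5-(triisopropylsilyloxy)-2H-chromen-6-yl]propanoyl}oxazolidin-2-one | CC(C)[Si](C(C)C)(C(C)C)Oc1cc(OC[C@@H](c2ccc3OC(C)(C)C=Cc3c2O[Si](C(C)C)(C(C)C)C(C)C)C(=O)N2[C@@H](Cc3ccccc3)COC2=O)cc(O[Si](C(C)C)(C(C)C)C(C)C)c1
F8 | step 13 | (3R,4R)-cis-3-[2,2-dimethyl-5-(triisopropylsilyloxy)-2H-chromen-6-yl]-5,7-bis(triisopropylsilyloxy)chroman-4-ol | CC1(C)C=Cc2c(ccc([C@@H]3COc4cc(O[Si](C(C)C)(C(C)C)C(C)C)cc(O[Si](C(C)C)(C(C)C)C(C)C)c4[C@@H]3O)c2O[Si](C(C)C)(C(C)C)C(C)C)O1
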